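Time can be taken out of this flask's question if you compare the two substrates over the same minutes.

common to all: left-handed substrate 0.050 M; right-handed substrate 0.050 M; added ligand 80 µM
- Thursday's: reagent 0.15 M; catalyst 70 µM; run made earlier
- Monday's: reagent 0.15 M; catalyst 110 µM; run made earlier
- Sunday's: reagent 0.075 M; catalyst 50 µM; run made earlier
- flask: reagent 0.150 M; catalyst 50 µM; time 3.0 min

- Thursday's (time / min: left-handed product / %, right-handed product / %, left-handed substrate / %): 0.167: 8, 2, 43; 0.500: 15, 2, 32; 0.833: 23, 0, 27; 1.33: 31, 7, 20; 2.00: 35, 6, 11; 2.50: 38, 9, 10; 3.00: 42, 13, 9
- Monday's (time / min: left-handed product / %, right-handed product / %, left-handed substrate / %): 0.167: 12, 0, 38; 0.500: 26, 2, 24; 0.833: 33, 7, 16; 1.33: 40, 9, 13; 2.00: 45, 11, 6; 2.50: 47, 12, 5; 3.00: 49, 14, 4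
- Sunday's (time / min: left-handed product / %, right-handed product / %, left-handed substrate / %): 0.250: 6, 0, 46; 0.833: 13, 0, 41; 1.33: 14, 4, 34; 2.00: 18, 2, 31; 3.00: 20, 2, 26

(standard deviation of a reading: 2 percentage points)

* excess of left-handed product over right-handed product in the product at 10 s
* excess of left-handed product over right-handed product in the product at 3.0 min
* part of the left-handed substrate and right-handed substrate charged together that has reacted at 3.0 min

- catalyst is single-handed; left-handed substrate and right-handed substrate are mirror images of each other, charged as a racemate, each of them at the stated concentration
- an excess is the difference of the two amounts in percent of their sum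
- an excess is below zero if the other one leads

Suppose each substrate falls in proportion to its own concentration and to one shared factor, catalyst times reagent. That factor may drift, yet it cancels, so the ratio s of the two rate constants equals the logarithmic loss of left-handed substrate over that of right-handed substrate. Monday's last row has more right-handed product than the other runs' last rows: from 50.0% each, 4% left-handed substrate is read to remain and, by difference from the right-handed product, 36.0% right-handed substrate, so s reads 7.69. This selectivity factor is a rough reading: Thursday's last row gives 5.70.

The products start in the ratio s, so the excess begins at s minus one over s plus one, 77.0%, my figure for 10 s.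

Sunday's run, with the catalyst charge of the asked flask and half its reagent, reads in its last row a logarithmic loss of 0.654 in left-handed substrate. Taking the rate as proportional to reagent, I reckon the asked flask's loss at 1.31, leaving 13.5% left-handed and, through s, 42.2% right-handed substrate: 44.3% reacted, at an excess of 64.7%.

The forecast gave 80%, 70% and 41%, with selectivity 8 to 10, “perhaps better at low catalyst”; its excesses stand above mine and its conversion below.

The flask gives an excess of 76.8% at 10 s and 67.3% at 3.0 min, with 40.8% reacted.

    2 reagent → homo dimer (k = 0.0291 /M/s)
    catalyst + added ligand ⇌ idle complex, settled at all times (K = 20400 /M)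
    reagent + catalyst + right-handed substrate → catalyst + right-handed product (k = 622 /M²/s)
    reagent + catalyst + left-handed substrate → catalyst + left-handed product (k = 4990 /M²/s)
    reagent ⇌ dormant form (K = 0.959, k = 0.138 /s)

This flask ends with 32% of its left-handed charge, and through s that means 86.2% of its right-handed charge; it holds 87%. The neighbour flask charged with 0.38 M of reagent keeps 8.0% of its left-handed charge, s gives 72.0% of the right-handed charge, and it holds 73%. There the early excess is 75.4%, and by the end the excess has come down to 54.6%.

All runs stem from a simulated flask from invented constants.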